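**Plan**

1. Retrosynthesis: the silyl ethers come off last; the C1'' carbinol goes back to the C8 aryl ketone; ring C is opened at C2–C3 and C4–C4a to an α-aryloxy diazoketone in which O1–C2 and C3–C4 already exist; O1–C2 is cut to a 2,6-dihydroxyaryl ketone and (S)-4-hydroxymandelic acid; C3''–C4'' and C2''–C3'' are cut to an alkyne, an aldehyde and an acetophenone.
2. Enabling feature: on ring A, C4a is the only free carbon ortho to O1 (C8 carries the acyl chain); it lies between O1 and the C5 methoxy group and para to C7–OH. C2 is the only group of the diazoketone that can migrate, so a Wolff shift inserts C3 next to C2 and the ketene/acylium carbon C4 acylates C4a, closing the six-membered ring C.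
3. Helpers: the diazo group (lost as N2 in the step) and the ketone oxidation level at C1'', which keeps ring A stable to acid and blocks C8; it is reduced afterwards.
4. Forward order: the side chain first (alkenylboron fragment added to a ring A chalcone), then the ring B/C2 unit through O1 (Mitsunobu), then ring C (steps 13 and 14), then C1'' reduction and desilylation.
5. Stereochemistry: C7'' from a Ti/(R)-BINOL propargylation; C3'' from a Rh/(S)-BINAP conjugate alkenylation; C2 from (S)-4-hydroxymandelic acid (inversion in the Mitsunobu step, retention in the Wolff shift); C1'' from hydride delivery by an Ipc2B group tethered to C7–OH.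

Key step: step 14

Assumption: the facial sense of the three reagent-controlled steps (3, 7 and 15) is taken from the accepted transition-state models of each reagent class; both antipodes of BINOL, BINAP and Ipc2BCl are available, so a sense found reversed on a model substrate would be met by the other antipode.
Abbreviations: TBS = tert-butyldimethylsilyl, TBSO = tert-butyldimethylsilyloxy, Ipc = isopinocampheyl; flavanone numbering (O1, C2–C4, C4a, C5–C8, C8a; rings A, B, C); side chain C1''–C9'' counted from C8.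

**Step 1**
Reactants: 1 methyl 3-(4-hydroxyphenyl)propanoate
Product: 2 methyl 3-[4-(TBSO)phenyl]propanoate
Conditions: TBSCl, imidazole, DMF, rt
Reagents that add atoms: tert-butyldimethylsilyl chloride, CC(C)(C)[Si](C)(C)Cl
Why: Imidazole-promoted silylation of the phenol masks the only acidic OH before the hydride and organometallic steps.

**Step 2**
Reactants: 2 methyl 3-[4-(TBSO)phenyl]propanoate
Product: 3 3-[4-(TBSO)phenyl]propanal
Conditions: i-Bu2AlH (1.1 equiv.), CH2Cl2, −78 °C; aqueous potassium sodium tartrate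
Reagents that add atoms: none
Why: Low-temperature half-reduction of the methyl ester stops at the aluminium hemiacetal, which should release the aldehyde on work-up.

**Step 3**
Reactants: 3 3-[4-(TBSO)phenyl]propanal
Product: 4 (S)-1-[4-(TBSO)phenyl]hex-5-yn-3-ol
Conditions: allenyltributylstannane, (R)-BINOL (20 mol%), Ti(OiPr)4 (10 mol%), 4 Å molecular sieves, CH2Cl2, −20 °C; aqueous NaHCO3
Reagents that add atoms: tributyl(propa-1,2-dien-1-yl)stannane, C=C=C[Sn](CCCC)(CCCC)CCCC
Why: Titanium–BINOL-catalysed asymmetric propargylation (SE2' addition of the allenylstannane to the activated aldehyde) should set C7'' as S by Re-face attack under control of the (R)-BINOL ligand.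

**Step 4**
Reactants: 4 (S)-1-[4-(TBSO)phenyl]hex-5-yn-3-ol
Product: 5 (S)-3-(TBSO)-1-[4-(TBSO)phenyl]hex-5-yne
Conditions: TBSCl, imidazole, DMF, rt
Reagents that add atoms: tert-butyldimethylsilyl chloride, CC(C)(C)[Si](C)(C)Cl
Why: Routine silyl ether formation at the secondary alcohol leaves the stereocenter untouched.

**Step 5**
Reactants: 6 1-(2,6-dihydroxy-4-methoxyphenyl)ethanone
Product: 7 1-[2,6-bis(allyloxy)-4-methoxyphenyl]ethanone
Conditions: allyl bromide (2.5 equiv.), K2CO3, DMF, 60 °C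
Reagents that add atoms: allyl bromide, C=CCBr
Why: Williamson bis-allylation protects both ring A phenols so that the later chalcone cannot cyclise by oxa-Michael addition.

**Step 6**
Reactants: 7 1-[2,6-bis(allyloxy)-4-methoxyphenyl]ethanone; 8 4-(TBSO)benzaldehyde
Product: 11 (E)-1-[2,6-bis(allyloxy)-4-methoxyphenyl]-3-[4-(TBSO)phenyl]prop-2-en-1-one, via aldol adduct 9 (not isolated), via mesylate 10 (not isolated)
Conditions: LiN(SiMe3)2, THF, −78 °C; 8; then MsCl, Et3N, 0 °C to rt
Reagents that add atoms: none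
Why: Directed aldol addition of the lithium enolate followed by mesylation and E1cB elimination should give the (E)-chalcone without the hydroxide of a Claisen–Schmidt condensation, which would cleave the aryl silyl ether.

**Step 7**
Reactants: 5 (S)-3-(TBSO)-1-[4-(TBSO)phenyl]hex-5-yne (1.6 equiv.); 11 (E)-chalcone
Product: 13 (3R,7S,E)-1-[2,6-bis(allyloxy)-4-methoxyphenyl]-7-(TBSO)-3,9-bis[4-(TBSO)phenyl]non-4-en-1-one, via alkenylcatecholborane 12 (not isolated)
Conditions: catecholborane, neat, 70 °C; then 11, [Rh(OH)((S)-binap)]2 (1.5 mol%), Et3N, dioxane/H2O (10:1), 40 °C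
Reagents that add atoms: none
Why: syn-Hydroboration gives the (E)-alkenylboronate, and the rhodium-catalysed asymmetric 1,4-addition (Hayashi–Miyaura reaction) should transfer the alkenyl group with retained geometry to the Si face of C3'' under control of (S)-BINAP, setting C3'' as R.

**Step 8**
Reactants: 13 bis-allyl ether ketone
Product: 14 (3R,7S,E)-1-(2,6-dihydroxy-4-methoxyphenyl)-7-(TBSO)-3,9-bis[4-(TBSO)phenyl]non-4-en-1-one
Conditions: Pd(PPh3)4 (5 mol%), morpholine, THF, 40 °C
Reagents that add atoms: none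
Why: Allyl transfer from the aryl ethers to morpholine through a π-allyl complex of zerovalent palladium frees both ring A phenols under neutral conditions that spare silyl ethers, ketone and alkene.

**Step 9**
Reactants: 15 (S)-4-hydroxymandelic acid
Product: 16 allyl (S)-2-hydroxy-2-(4-hydroxyphenyl)acetate
Conditions: allyl bromide, KHCO3, DMF, rt
Reagents that add atoms: allyl bromide, C=CCBr
Why: Hydrogen carbonate deprotonates only the carboxylic acid, so O-alkylation of the carboxylate leaves the phenol, the carbinol and the stereocenter untouched.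

**Step 10**
Reactants: 16 allyl (S)-2-hydroxy-2-(4-hydroxyphenyl)acetate
Product: 17 allyl (S)-2-hydroxy-2-[4-(TBSO)phenyl]acetate
Conditions: TBSCl (1.05 equiv.), imidazole, CH2Cl2, 0 °C
Reagents that add atoms: tert-butyldimethylsilyl chloride, CC(C)(C)[Si](C)(C)Cl
Why: The more acidic, unhindered phenol should be silylated in preference to the deactivated α-hydroxy ester OH.

**Step 11**
Reactants: 14 dihydroxyaryl ketone; 17 allyl (S)-2-hydroxy-2-[4-(TBSO)phenyl]acetate
Product: 18 allyl (R)-2-{3-hydroxy-5-methoxy-2-[(3R,7S,E)-7-(TBSO)-3,9-bis(4-TBSO-phenyl)non-4-enoyl]phenoxy}-2-[4-(TBSO)phenyl]acetate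
Conditions: PPh3, DIAD, toluene, 0 °C to rt
Reagents that add atoms: none
Why: Mitsunobu etherification displaces the activated mandelate carbinol by one of the two equivalent phenols in an SN2 step with inversion (S to R), and it should stop at the monoether because the remaining OH is locked in a hydrogen bond to the C1'' ketone.

**Step 12**
Reactants: 18 allyl ester
Product: 19 (R)-2-{3-hydroxy-5-methoxy-2-[(3R,7S,E)-7-(TBSO)-3,9-bis(4-TBSO-phenyl)non-4-enoyl]phenoxy}-2-[4-(TBSO)phenyl]acetic acid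
Conditions: Pd(PPh3)4 (5 mol%), N-methylaniline, THF, rt
Reagents that add atoms: none
Why: Neutral palladium-catalysed allyl ester cleavage gives the acid without a basic hydrolysis that could epimerise the future C2.

**Step 13**
Reactants: 19 α-aryloxy acid
Product: 21 (R)-1-diazo-3-(aryloxy)-3-[4-(TBSO)phenyl]propan-2-one (aryloxy as in 19), via acid chloride 20 (not isolated)
Conditions: 1-chloro-N,N,2-trimethylpropenylamine, CH2Cl2, 0 °C; then CH2N2 (3 equiv.), Et2O, −10 to 0 °C
Reagents that add atoms: diazomethane, C=[N+]=[N-]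
Why: Base-free acid chloride formation and acylation of diazomethane (first stage of an Arndt–Eistert sequence) should give the diazoketone without racemisation through a ketene, while the chelated C7–OH is too weakly acidic to be methylated.

**Step 14**
Reactants: 21 (R)-diazoketone
Product: 23 (S)-7-hydroxy-5-methoxy-8-[(3R,7S,E)-7-(TBSO)-3,9-bis(4-TBSO-phenyl)non-4-enoyl]-2-[4-(TBSO)phenyl]chroman-4-one, via ketene 22 (not isolated)
Conditions: hν (420 nm LED), CH2Cl2 (0.005 M), −40 °C; then TfOH (5 mol%), −40 to 0 °C; Et3N quench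
Reagents that add atoms: none
Why: Proposed new method: irradiation of the α-diazoketone triggers a Wolff rearrangement in which C2, the only group that can migrate, shifts from the acyl carbon (the future C4) to the diazo carbon (the future C3) with loss of N2, forming the C2–C3 bond and ketene 22; catalytic TfOH then protonates the ketene at C3 to an acylium ion that acylates C4a, forming the C4–C4a bond. The closest known reaction types are the Arndt–Eistert homologation (Wolff shift with retention at the migrating carbon) and the acid-catalysed intramolecular Friedel–Crafts acylation of aryl ethers by ketene-type acyl donors that gives chroman-4-ones; their union in one flask on an α-aryloxy-α-aryl diazoketone is the untested part. Ring C closes in a six-membered Friedel–Crafts mode, exo with respect to the acylium π bond (6-exo-dig), the arene carbon C4a attacking the sp carbon C4. No new stereocenter forms, and C2 keeps its configuration because the 1,2-shift is suprafacial with retention, so the R diazoketone should give the 2S flavanone. The step needs C-acylation at C4a in preference to carbene insertion, ketene dimerisation, O-acylation and loss of the aryloxide from C2: the acyclic diazoketone rearranges in concert from its s-Z conformer, C8 is blocked so C4a is the only free position ortho to O1 and is activated by O1, the C5 methoxy group and the para C7 hydroxyl, the C7–OH is hydrogen-bonded to the C1'' ketone and cannot reach C4, and high dilution at low temperature with only catalytic acid disfavours the bimolecular and ionising pathways.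

**Step 15**
Reactants: 23 flavanone diketone
Product: 26 (S)-7-hydroxy-8-[(1S,3R,7S,E)-1-hydroxy-7-(TBSO)-3,9-bis(4-TBSO-phenyl)non-4-enyl]-5-methoxy-2-[4-(TBSO)phenyl]chroman-4-one, via aryloxyborinate 24 (not isolated), via cyclic boronate 25 (not isolated)
Conditions: (+)-Ipc2BCl (1.2 equiv.), i-Pr2NEt, THF, −25 °C to rt; then HN(CH2CH2OH)2
Reagents that add atoms: none
Why: In this borinate-tethered intramolecular asymmetric reduction of an o-hydroxyaryl ketone, C7–OH binds the Ipc2B unit and a β-hydride of one isopinocampheyl group is delivered through a cyclic transition state only to the adjacent C1'' carbonyl (C4=O, para to that OH, is out of reach), the (+) reagent being expected to attack the Re face and give the 1''S carbinol.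

**Step 16**
Reactants: 26 tetrasilyl ether
Product: 27 (S)-7-hydroxy-8-[(1S,3R,7S,E)-1,7-dihydroxy-3,9-bis(4-hydroxyphenyl)non-4-en-1-yl]-2-(4-hydroxyphenyl)-5-methoxychroman-4-one (CNP0415883.1)
Conditions: HF·pyridine, pyridine, THF, 0 °C to rt
Reagents that add atoms: none
Why: Buffered fluoride cleavage of the three aryl and one alkyl silyl ethers should neither open the base-sensitive flavanone nor ionise the benzylic carbinol.

**Compound list**

1 | methyl 3-(4-hydroxyphenyl)propanoate | COC(=O)CCc1ccc(O)cc1 | starting material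
2 | methyl 3-[4-(TBSO)phenyl]propanoate | COC(=O)CCc1ccc(O[Si](C)(C)C(C)(C)C)cc1 | intermediate
3 | 3-[4-(TBSO)phenyl]propanal | O=CCCc1ccc(O[Si](C)(C)C(C)(C)C)cc1 | intermediate
4 | (S)-1-[4-(TBSO)phenyl]hex-5-yn-3-ol | C#CC[C@@H](O)CCc1ccc(O[Si](C)(C)C(C)(C)C)cc1 | intermediate
5 | (S)-3-(TBSO)-1-[4-(TBSO)phenyl]hex-5-yne | C#CC[C@@H](O[Si](C)(C)C(C)(C)C)CCc1ccc(O[Si](C)(C)C(C)(C)C)cc1 | intermediate
6 | 1-(2,6-dihydroxy-4-methoxyphenyl)ethanone | CC(=O)c1c(O)cc(OC)cc1O | starting material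
7 | 1-[2,6-bis(allyloxy)-4-methoxyphenyl]ethanone | CC(=O)c1c(OCC=C)cc(OC)cc1OCC=C | intermediate
8 | 4-(TBSO)benzaldehyde | O=Cc1ccc(O[Si](C)(C)C(C)(C)C)cc1 | starting material
9 | 1-[2,6-bis(allyloxy)-4-methoxyphenyl]-3-hydroxy-3-[4-(TBSO)phenyl]propan-1-one (racemic, lithium alkoxide in the flask) | OC(CC(=O)c1c(OCC=C)cc(OC)cc1OCC=C)c1ccc(O[Si](C)(C)C(C)(C)C)cc1 | intermediate (not isolated)
10 | methanesulfonate of 9 | CS(=O)(=O)OC(CC(=O)c1c(OCC=C)cc(OC)cc1OCC=C)c1ccc(O[Si](C)(C)C(C)(C)C)cc1 | intermediate (not isolated)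
11 | (E)-1-[2,6-bis(allyloxy)-4-methoxyphenyl]-3-[4-(TBSO)phenyl]prop-2-en-1-one | O=C(/C=C/c1ccc(O[Si](C)(C)C(C)(C)C)cc1)c1c(OCC=C)cc(OC)cc1OCC=C | intermediate
12 | 2-[(S,E)-4-(TBSO)-6-(4-TBSO-phenyl)hex-1-enyl]-1,3,2-benzodioxaborole | O1c2ccccc2OB1/C=C/C[C@@H](O[Si](C)(C)C(C)(C)C)CCc1ccc(O[Si](C)(C)C(C)(C)C)cc1 | intermediate (not isolated)
13 | (3R,7S,E)-1-[2,6-bis(allyloxy)-4-methoxyphenyl]-7-(TBSO)-3,9-bis[4-(TBSO)phenyl]non-4-en-1-one | O=C(C[C@H](/C=C/C[C@@H](O[Si](C)(C)C(C)(C)C)CCc1ccc(O[Si](C)(C)C(C)(C)C)cc1)c1ccc(O[Si](C)(C)C(C)(C)C)cc1)c1c(OCC=C)cc(OC)cc1OCC=C | intermediate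
14 | (3R,7S,E)-1-(2,6-dihydroxy-4-methoxyphenyl)-7-(TBSO)-3,9-bis[4-(TBSO)phenyl]non-4-en-1-one | O=C(C[C@H](/C=C/C[C@@H](O[Si](C)(C)C(C)(C)C)CCc1ccc(O[Si](C)(C)C(C)(C)C)cc1)c1ccc(O[Si](C)(C)C(C)(C)C)cc1)c1c(O)cc(OC)cc1O | intermediate
15 | (S)-4-hydroxymandelic acid | O[C@H](C(=O)O)c1ccc(O)cc1 | starting material
16 | allyl (S)-2-hydroxy-2-(4-hydroxyphenyl)acetate | O[C@H](C(=O)OCC=C)c1ccc(O)cc1 | intermediate
17 | allyl (S)-2-hydroxy-2-[4-(TBSO)phenyl]acetate | O[C@H](C(=O)OCC=C)c1ccc(O[Si](C)(C)C(C)(C)C)cc1 | intermediate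
18 | allyl (R)-2-{3-hydroxy-5-methoxy-2-[(3R,7S,E)-7-(TBSO)-3,9-bis(4-TBSO-phenyl)non-4-enoyl]phenoxy}-2-[4-(TBSO)phenyl]acetate | O=C(C[C@H](/C=C/C[C@@H](O[Si](C)(C)C(C)(C)C)CCc1ccc(O[Si](C)(C)C(C)(C)C)cc1)c1ccc(O[Si](C)(C)C(C)(C)C)cc1)c1c(O)cc(OC)cc1O[C@@H](C(=O)OCC=C)c1ccc(O[Si](C)(C)C(C)(C)C)cc1 | intermediate
19 | (R)-2-(aryloxy)-2-[4-(TBSO)phenyl]acetic acid (aryloxy as in 18) | O=C(C[C@H](/C=C/C[C@@H](O[Si](C)(C)C(C)(C)C)CCc1ccc(O[Si](C)(C)C(C)(C)C)cc1)c1ccc(O[Si](C)(C)C(C)(C)C)cc1)c1c(O)cc(OC)cc1O[C@@H](C(=O)O)c1ccc(O[Si](C)(C)C(C)(C)C)cc1 | intermediate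
20 | acid chloride of 19 | O=C(C[C@H](/C=C/C[C@@H](O[Si](C)(C)C(C)(C)C)CCc1ccc(O[Si](C)(C)C(C)(C)C)cc1)c1ccc(O[Si](C)(C)C(C)(C)C)cc1)c1c(O)cc(OC)cc1O[C@@H](C(=O)Cl)c1ccc(O[Si](C)(C)C(C)(C)C)cc1 | intermediate (not isolated)
21 | (R)-1-diazo-3-(aryloxy)-3-[4-(TBSO)phenyl]propan-2-one | O=C(C[C@H](/C=C/C[C@@H](O[Si](C)(C)C(C)(C)C)CCc1ccc(O[Si](C)(C)C(C)(C)C)cc1)c1ccc(O[Si](C)(C)C(C)(C)C)cc1)c1c(O)cc(OC)cc1O[C@@H](C(=O)C=[N+]=[N-])c1ccc(O[Si](C)(C)C(C)(C)C)cc1 | intermediate
22 | (S)-3-(aryloxy)-3-[4-(TBSO)phenyl]prop-1-en-1-one (ketene) | O=C(C[C@H](/C=C/C[C@@H](O[Si](C)(C)C(C)(C)C)CCc1ccc(O[Si](C)(C)C(C)(C)C)cc1)c1ccc(O[Si](C)(C)C(C)(C)C)cc1)c1c(O)cc(OC)cc1O[C@@H](C=C=O)c1ccc(O[Si](C)(C)C(C)(C)C)cc1 | intermediate (not isolated)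
23 | (S)-7-hydroxy-5-methoxy-8-[(3R,7S,E)-7-(TBSO)-3,9-bis(4-TBSO-phenyl)non-4-enoyl]-2-[4-(TBSO)phenyl]chroman-4-one | COc1cc(O)c(C(=O)C[C@H](/C=C/C[C@@H](O[Si](C)(C)C(C)(C)C)CCc2ccc(O[Si](C)(C)C(C)(C)C)cc2)c2ccc(O[Si](C)(C)C(C)(C)C)cc2)c2c1C(=O)C[C@@H](c1ccc(O[Si](C)(C)C(C)(C)C)cc1)O2 | intermediate
24 | diisopinocampheylborinate of the C7–OH of 23 | COc1cc(OB([C@H]3C[C@H]4C[C@@H]([C@@H]3C)C4(C)C)[C@H]3C[C@H]4C[C@@H]([C@@H]3C)C4(C)C)c(C(=O)C[C@H](/C=C/C[C@@H](O[Si](C)(C)C(C)(C)C)CCc2ccc(O[Si](C)(C)C(C)(C)C)cc2)c2ccc(O[Si](C)(C)C(C)(C)C)cc2)c2c1C(=O)C[C@@H](c1ccc(O[Si](C)(C)C(C)(C)C)cc1)O2 | intermediate (not isolated)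
25 | cyclic isopinocampheylboronate bridging O7 and the C1'' oxygen (4H-1,3,2-benzodioxaborin) | COc1cc3OB([C@H]5C[C@H]6C[C@@H]([C@@H]5C)C6(C)C)O[C@@H](C[C@H](/C=C/C[C@@H](O[Si](C)(C)C(C)(C)C)CCc4ccc(O[Si](C)(C)C(C)(C)C)cc4)c4ccc(O[Si](C)(C)C(C)(C)C)cc4)c3c2c1C(=O)C[C@@H](c1ccc(O[Si](C)(C)C(C)(C)C)cc1)O2 | intermediate (not isolated)
26 | (S)-7-hydroxy-8-[(1S,3R,7S,E)-1-hydroxy-7-(TBSO)-3,9-bis(4-TBSO-phenyl)non-4-enyl]-5-methoxy-2-[4-(TBSO)phenyl]chroman-4-one | COc1cc(O)c([C@@H](O)C[C@H](/C=C/C[C@@H](O[Si](C)(C)C(C)(C)C)CCc2ccc(O[Si](C)(C)C(C)(C)C)cc2)c2ccc(O[Si](C)(C)C(C)(C)C)cc2)c2c1C(=O)C[C@@H](c1ccc(O[Si](C)(C)C(C)(C)C)cc1)O2 | intermediate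
27 | (S)-7-hydroxy-8-[(1S,3R,7S,E)-1,7-dihydroxy-3,9-bis(4-hydroxyphenyl)non-4-en-1-yl]-2-(4-hydroxyphenyl)-5-methoxychroman-4-one | COc1cc(O)c([C@@H](O)C[C@H](/C=C/C[C@@H](O)CCc2ccc(O)cc2)c2ccc(O)cc2)c2c1C(=O)C[C@@H](c1ccc(O)cc1)O2 | target

**Step count and risks**

Total steps: 16. Longest linear sequence: 12 steps (1, 2, 3, 4, 7, 8, 11, 12, 13, 14, 15, 16).

Steps most likely to fail:

1. Step 14 (Wolff rearrangement and Friedel–Crafts closure in one flask). The rearrangement may be overtaken by carbene side reactions or by dimerisation of the ketene before it is acylated. The acid may also cause loss of the ring A aryloxide from C2 or erosion of the C2 configuration by ring opening. The fallback sets out from 21 and comes back at 23, and it makes the two bonds in two separate known operations. Silver-catalysed Wolff rearrangement in aqueous THF (AgO2CPh, Et3N, sonication; Arndt–Eistert homologation, retention at C2) would give the homologated (S)-3-(aryloxy)-3-[4-(TBSO)phenyl]propanoic acid F1. Trifluoroacetic anhydride in CH2Cl2 at 0 °C would convert it into the mixed trifluoroacetic anhydride F2, which should cyclise onto C4a by intramolecular Friedel–Crafts acylation to give 23.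

2. Step 15 (tethered reduction of the C1'' ketone). Excess reagent may reduce C4=O intermolecularly, the hydride may be delivered to the wrong face, or the benzylic oxygen may be lost reductively through the boron chelate. The fallback sets out from 23 and comes back at 27, and it replaces the boron tether by a silicon hydride tether. Silylation of C7–OH with i-Pr2SiHCl and imidazole would give the aryloxy(diisopropyl)silane F3. Intramolecular hydrosilylation of the neighbouring C1'' ketone, catalysed by a cationic rhodium complex of a chiral bisphosphine (for example [Rh(cod)2]OTf with a DuPHOS-type ligand), would give the cyclic diisopropylsilylene acetal F4. The conditions of step 16 (HF·pyridine) would then remove the silylene together with the TBS groups and give 27.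

3. Step 11 (Mitsunobu etherification). Alkylation of the hindered, hydrogen-bonded phenol may be slow, and partial ionisation of the activated mandelate would erode the configuration of the future C2. The fallback sets out from 17 and 14 and comes back at 18, and it forms the O1–C2 bond by carbene O–H insertion instead of SN2 displacement. Oxidation of 17 (TEMPO cat., NaOCl, KBr, CH2Cl2/H2O, 0 °C) would give the α-keto ester allyl 2-oxo-2-[4-(TBSO)phenyl]acetate F5. Condensation with TsNHNH2 would give the tosylhydrazone F6, and DBU (Bamford–Stevens) would give allyl 2-diazo-2-[4-(TBSO)phenyl]acetate F7. Enantioselective O–H insertion of the carbene from F7 into one phenol of 14 (PdCl2(PhCN)2, chiral spiro bis(oxazoline) ligand, NaB[3,5-(CF3)2C6H3]4, CHCl3) should give 18, with the ligand antipode chosen for the R ether.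

**Further compounds**

F1 | step 14 | (S)-3-{3-hydroxy-5-methoxy-2-[(3R,7S,E)-7-(TBSO)-3,9-bis(4-TBSO-phenyl)non-4-enoyl]phenoxy}-3-[4-(TBSO)phenyl]propanoic acid | O=C(C[C@H](/C=C/C[C@@H](O[Si](C)(C)C(C)(C)C)CCc1ccc(O[Si](C)(C)C(C)(C)C)cc1)c1ccc(O[Si](C)(C)C(C)(C)C)cc1)c1c(O)cc(OC)cc1O[C@@H](CC(=O)O)c1ccc(O[Si](C)(C)C(C)(C)C)cc1
F2 | step 14 | mixed trifluoroacetic anhydride of F1 | O=C(C[C@H](/C=C/C[C@@H](O[Si](C)(C)C(C)(C)C)CCc1ccc(O[Si](C)(C)C(C)(C)C)cc1)c1ccc(O[Si](C)(C)C(C)(C)C)cc1)c1c(O)cc(OC)cc1O[C@@H](CC(=O)OC(=O)C(F)(F)F)c1ccc(O[Si](C)(C)C(C)(C)C)cc1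
F3 | step 15 | 7-O-(diisopropylsilyl) ether of 23 | COc1cc(O[SiH](C(C)C)C(C)C)c(C(=O)C[C@H](/C=C/C[C@@H](O[Si](C)(C)C(C)(C)C)CCc2ccc(O[Si](C)(C)C(C)(C)C)cc2)c2ccc(O[Si](C)(C)C(C)(C)C)cc2)c2c1C(=O)C[C@@H](c1ccc(O[Si](C)(C)C(C)(C)C)cc1)O2
F4 | step 15 | cyclic diisopropylsilylene acetal bridging O7 and the (S)-C1'' oxygen | COc1cc3O[Si](C(C)C)(C(C)C)O[C@@H](C[C@H](/C=C/C[C@@H](O[Si](C)(C)C(C)(C)C)CCc4ccc(O[Si](C)(C)C(C)(C)C)cc4)c4ccc(O[Si](C)(C)C(C)(C)C)cc4)c3c2c1C(=O)C[C@@H](c1ccc(O[Si](C)(C)C(C)(C)C)cc1)O2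
F5 | step 11 | allyl 2-oxo-2-[4-(TBSO)phenyl]acetate | C=CCOC(=O)C(=O)c1ccc(O[Si](C)(C)C(C)(C)C)cc1
F6 | step 11 | tosylhydrazone of F5 | C=CCOC(=O)C(=NNS(=O)(=O)c1ccc(C)cc1)c1ccc(O[Si](C)(C)C(C)(C)C)cc1
F7 | step 11 | allyl 2-diazo-2-[4-(TBSO)phenyl]acetate | C=CCOC(=O)C(=[N+]=[N-])c1ccc(O[Si](C)(C)C(C)(C)C)cc1
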